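If X (the complex) shares a flask with L (the incoming ligand) and D (a further species), then before we look for J (X with one ligand exchanged), we ask what D takes.

| flask | X | L | D | remark | time |
|---|---|---|---|---|---|
| Wednesday's | 1 mM | 0.28 mM | 0.30 mM | run made earlier |  |
| Saturday's | 1 mM | 0.85 mM | 0.30 mM | run made earlier |  |
| larch | 1.0 mM | 1.20 mM | 0.300 mM |  | 50 min |
| oak | 1.0 mM | 0.500 mM | 0.300 mM |  | 50 min |

| run | time / min | J / % | Q / % | X / % |
|---|---|---|---|---|
| Wednesday's | 2.50 | 3.6 | 1.6 | 73.5 |
| Wednesday's | 8.00 | 0.4 | 0 | 73.6 |
| Wednesday's | 15.0 | 1.7 | 0 | 73.8 |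
| Wednesday's | 20.0 | 0 | 1.6 | 70.8 |
| Wednesday's | 30.0 | 0 | 0 | 72.6 |
| Wednesday's | 40.0 | 0 | 0 | 72.6 |
| Wednesday's | 50.0 | 0 | 1.7 | 71.7 |
| Saturday's | 8.00 | 47.6 | 2.3 | 21.4 |
| Saturday's | 15.0 | 48.1 | 1.8 | 21.4 |
| Saturday's | 20.0 | 47.3 | 3.6 | 19.6 |
| Saturday's | 30.0 | 48.4 | 3.9 | 20.7 |
| Saturday's | 40.0 | 48.6 | 0.7 | 19.8 |
| Saturday's | 50.0 | 47.5 | 0.2 | 19.8 |

(standard deviation of a reading: 1 percentage point)

- the analysis behind the earlier runs scatters by 1 percentage point, standard deviation

1. which of these holds the largest part of the X at the end of larch (J / X / Q)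
2. which of these holds the largest part of the X at the end of oak (J / X / Q)
3. final J in oak, as a percentage of the X charged

The readings form a ladder of times. On the fastest rung, Wednesday's X has already fallen to 73.5% by 2.50 min. At 50.0 min, 26.6% of it is missing from X, J and Q (two exchanged), close to the 0.28 mM of L charged. So D seems to act as a scavenger, turning early J into something unseen.

On the next rung, Saturday's unseen share averages 29.5%, which matches D's 0.30 mM against 1 mM of X. J stands at 47.9% from 8.00 min onward. On the slowest rung, Saturday's Q stays much less than J, and neither drifts up to 50.0 min.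

So we count the spare L, 20.0% in oak: charged L minus charged D, as a share of the X charged. Once D is used, the spare L must equal J, plus Q counted double, plus free L.

Saturday's spare is 55.0%, so J falls 7.1 percentage points short. Going round once more, we take that shortfall to shrink roughly with the square of the spare, which is our guess for a product made from J and L together. Oak then gives J near 19.1%, below the 50.0% of X that we reckon its L leaves, so we expect X to lead there. Larch's spare of 90.0% exceeds the 70.0% of X that D leaves, so we expect J to lead, with some Q.

The forecast named J for larch and X for oak, with J at 20% (17% to 23%), slightly above our figure, holding that “D appears to trap the first J formed”.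

Larch ends with J 54.1%, Q 10.6% and X 5.30%; oak ends with X 50.4% and J 19.4%.

    X + L ⇌ G + J (K = 73.0, k = 46.0 /M/s)
    J + L ⇌ G + Q (K = 1.40, k = 20.0 /M/s)
    J + D → Z (k = 190 /M/s)

Oak's spare of 20.0% comes back as J 19.4%, doubled Q 0.288% and free L 0.263%. In oak, J ends this low partly through the step from J and D to Z, the largest single effect: without that step, oak would hold J at 47.7% instead of 19.4%. A neighbour of oak charged with 0.12 mM of D has a spare of 38.0% and ends with J at 36.5%.

The readings stem from a simulated flask with constants of no real substance; noise was put on by code.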